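The constants that the runs can give begin with dissolution, the first rung of the ladder in the teal run.

| setting | teal | red | east | west | south-east |
|---|---|---|---|---|---|
| solid substrate | 0.080 M | 0.32 M | 0.16 M | 0.16 M | 0.16 M |
| temperature | 15 °C | 37 °C | 5 °C | 45 °C | 25 °C |
| remark | run made earlier | run made earlier |  |  |  |
| time |  |  | 2.5 h | 2.5 h | 2.5 h |

- teal (time / min: target / %, solid substrate / %): 8.00: 0.9, 69.2; 15.0: 4.1, 47.6; 25.0: 10.9, 22.0; 50.0: 29.4, 0; 90.0: 46.4, 0.5
- red (time / min: target / %, solid substrate / %): 2.50: 0.4, 97.6; 5.00: 2.2, 95.5; 8.00: 1.7, 92.8; 15.0: 6.2, 85.5; 30.0: 10.0, 73.1

(each reading ± 0.5 percentage points)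

- solid substrate is a solid; its amount is given per volume of the solution
- the numbers in the tables scatter by 0.5 percentage points (one standard deviation)
- steps thought possible: starting material <-> target; solid substrate <-> starting material; starting material <-> isomer of the product; target <-> isomer of the product
- at the start none of the solid substrate is in solution
- what has only dissolved of solid substrate counts as not reacted

1. which flask leads in amount of target, in percent of the solid substrate charged ("all alike" within 1.5 percentage points) (east / west / south-east / all alike)
2. how much target is there at the end, in percent of the solid substrate charged: east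
3. how much target is there at the end, in percent of the solid substrate charged: west
4. how much target is there at the end, in percent of the solid substrate charged: south-east

In the teal run the solid feeds the solution at a mean 0.00308 M min⁻¹ up to the first reading, with a mean 0.0120 M dissolved and not yet target. Between the second and third readings the feed is 0.00205 M min⁻¹ at 0.0462 M. Replacing each curve by its mean and drawing a straight line through these two points, the feed falls by 0.0302 min⁻¹ per unit of [starting material]. It reaches zero at 0.114 M, the ceiling on [starting material], its solubility. The line's time scale is 33.1 min. For the red run, between its fourth and fifth readings, the line gives 0.00222 M min⁻¹, while the reading is 0.00265 M min⁻¹; the line takes as [starting material] all that has left the solid and is not target, so any isomer of the product is counted in it.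

The next rung is conversion. After the teal solid has gone, target grows at 0.00684 min⁻¹ of the remainder, counted as starting material, which is slower than dissolution. Assuming a factor of 2 per ten degrees gives 0.00342 min⁻¹ in east, a time of 292 min, longer than the run. East's charge of 0.16 M exceeds the ceiling, so this reckoning has [starting material] climb to 71.3 % of charge, averaging 0.0888 M, and gives 28.5 % target. On the slowest rung, target's share of what left the red solid falls from 42.8 % to 37.2 %, so this reckoning doubts any warm lead but sizes no warm flask.

The forecast differs. It names west as leader, with 36 % in east, 60 % in west and 58 % in south-east, and its grounds include that the slowdown “suggests a plateau near 60% target”.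

South-east leads with 33.4 %, against 20.8 % in east and 3.45 % in west.

    starting material ⇌ target (K = 2.10, k = 7.83 × 10⁻⁴ s⁻¹, Ea = 97.0 kJ mol⁻¹, ΔH = −12.0 kJ mol⁻¹)
    solid substrate ⇌ starting material, rate k2*(cs2 - [starting material]) while solid is left; crystals form when [starting material] > cs2 (solubility = 0.120 M, k = 4.70 × 10⁻⁴ s⁻¹)
    starting material ⇌ isomer of the product (K = 34.6, k = 2.57 × 10⁻⁵ s⁻¹, Ea = 109 kJ mol⁻¹, ΔH = 8.00 kJ mol⁻¹)
    target ⇌ isomer of the product (k = 1.58 × 10⁻⁴ s⁻¹, Ea = 100 kJ mol⁻¹)
    (constants at 25 °C)

East ends with [starting material] at 0.109 M, which is 67.9 % of charge against the reckoned 71.3 %, and with 10.1 % still solid. Its target stands below the reckoned 28.5 %. A neighbouring flask is east with 0.27 M charged, and there the same ceiling is 42.2 % of charge. That flask gives 40.2 % starting material, with 46.8 % still solid and 12.3 % target.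

(Readings and results stem from a simulated flask for substances that don't exist; scatter was added.)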